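## Analysis of the target

The target 14 is 5-bromo-2-(3,5-dibromo-2-methoxyphenoxy)phenol, a tribrominated diaryl ether of two benzene rings joined through one oxygen. Ring A is numbered C1 (ether oxygen), C2 (methoxy), C3 and C5 (bromine); ring B is numbered C1' (ether oxygen), C6' (free hydroxyl) and C4' (bromine), with hydrogen at C2', C3' and C5'. There is no stereocenter, so the whole problem is one of regiochemistry. The sensitive groups are the three aryl C–Br bonds, the free phenol, and a methyl ether that must stay distinct from that phenol. The C–Br bonds exclude halogen–metal exchange and make copper- or palladium-mediated C–O coupling unselective. Three things make the synthesis hard: both ether carbons carry an ortho oxygen, the two rings are brominated differently, and the two phenolic oxygens end in different states (OMe on ring A, OH on ring B). The strategy rests on ring B, where the oxygens sit on the neighbouring carbons C1' and C6' and the bromine at C4' is para to C1' and meta to C6'. A two-carbon unit carrying both oxygens leaves exactly this pattern when it bridges C3 and C6 of a 2-pyrone brominated at C4, so ring B can be built around an ether oxygen that is already attached to ring A.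

## Retrosynthetic reasoning

Disconnection 1 (O–Si at C6'). The target 14 is traced back to its trimethylsilyl ether 13. The silyl ether is the form in which ring construction delivers the ring B oxygen, and it can be removed under conditions that cannot touch the ring A methyl ether. The forward step only has to hydrolyse an aryl silyl ether.

Disconnection 2 (C1'–C2' and C5'–C6' of ring B). Ring B of 13 is cut at the two bonds flanking the oxygenated pair C1'/C6'. Carbons C2'–C5' become C6–C3 of the bromopyrone 10, and C1'/C6' become the two alkene carbons of the ketene acetal 8. The cut is made here and not at the diaryl ether bond for two reasons. A metal-mediated C–O coupling would have to tell three C–Br bonds from its own leaving group. A nucleophilic aromatic substitution would need an activating group that must afterwards be turned into the hydroxyl. With ring B grown around the existing oxygen, the ether link is an ordinary alkyl aryl ether bond, the C4' bromine is carried in by C4 of 10, and the two oxygens arrive differentiated. The forward reaction has to be a regioselective [4+2] cycloaddition joining the aryloxy carbon of 8 to C6 of 10, followed by loss of the lactone bridge and of one silyloxy group together with the C1' hydrogen.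

Disconnection 3 (the two O–Si bonds of 8). The ketene acetal 8 is the doubly silylated enol form of the aryloxyacetic acid 6, reached through the silyl ester 7. Two identical silyl groups mean that no alkene geometry has to be controlled. The forward step must enolise without a base strong enough to metalate ring A or attack a C–Br bond, which points to a silyl triflate with a tertiary amine.

Disconnection 4 (O–CH2 of 6). Cutting the alkyl aryl ether bond gives the phenol 4 and bromoacetic acid 5. The forward step is a phenoxide alkylation at a primary carbon, and it supplies both future ring B carbons C1' and C6' at the correct oxidation level.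

Disconnection 5 (C1–O of ring A, then O–CH3). The hydroxyl of 4 is traced back, through the formate 3, to the formyl group of the aldehyde 2, and 2 to the hydroxy aldehyde 1 by removal of the methyl group. In 1 both bromines already sit ortho and para to the oxygen that becomes the methoxy group. Brominating a methoxyphenol that has a free hydroxyl would be steered by that hydroxyl to the wrong carbons. Methylating first and then converting the formyl carbon to oxygen means the two ring A oxygens are never equivalent. The forward oxidation needs aryl migration, not hydride migration.

Disconnection 6 (C4–Br of 10). The bromopyrone 10 is traced back to the hydroxypyrone 9 by exchanging bromine for the hydroxyl of a vinylogous acid. The forward step must activate that oxygen and deliver bromide at C4 without opening the lactone.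

## Alternatives that were turned down

Alternative 1: Ring A is cut at C1–C6 and C3–C4 instead. This gives the aryloxyacetone A2, which carries ring B as its tosylate, and bromomalonaldehyde A3, which supplies C4, C5 with its bromine, and C6. In the forward direction a twofold aldol condensation with loss of two molecules of water would close ring A and give the phenol A1.
- For it: C5–Br is fixed by the building block. The new C2 hydroxyl is free, so it can direct the missing bromine to C3 (its only open ortho position) and then be methylated, while the tosylate keeps the ring B oxygen distinct. The reagents are cheap and not moisture-sensitive.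
- Against it: the methyl group of A2 (the future C3) is only weakly acidic, so the ring-closing second aldol has to compete with self-condensation of A3. A3 is also an alpha-bromo aldehyde and can alkylate the enolate with loss of bromide. The dependable versions of this phenol synthesis use doubly activated ketones.
- Step economy: three steps follow the key step (bromination at C3, O-methylation, detosylation), and A2 needs about three steps of its own, for a linear sequence of about seven.
- Comparison: alternative 1 is stronger in the robustness of its reagents and in protecting the ring B oxygen with a stable sulfonate. The chosen strategy offers all three bromines in place before ring formation, no late bromination, and a single mild step after the ring is closed.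

Alternative 2: The disconnection is at O–C1 and at the C2 oxygen (as C2–B) of ring A, going back to an aryne. The iodo triflate A5 is treated with Me3SiCH2MgCl to release the aryne spanning C1 and C2. The magnesium phenolate of A6 adds at C1, the aryne carbon remote from the C3 bromine, and the resulting C2–magnesium bond is trapped by a pinacol borate ester to give the boronate A4. Oxidation of the C–B bond, O-methylation and removal of the methoxymethyl group would follow.
- For it: it is convergent, it forms the diaryl ether bond and installs the C2 oxygen handle in one operation, and the regiochemistry is dictated by the inductive effect of the C3 bromine.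
- Against it: the C2 aryl–magnesium intermediate has bromine on the neighbouring C3 and is itself an aryne precursor, so loss of bromide would scramble the substitution pattern. The Grignard reagent can also exchange with the C–Br bonds of both partners. An ortho-substituted phenolate is a modest aryne nucleophile. A5 and A6 each need their own preparation, and three steps follow the key step.
- Comparison: alternative 2 is more convergent, and its C–O bond formation is a fast polar process at low temperature. That is a real advantage over a thermal cycloaddition with a pyrone that is only moderately electron-poor. The chosen strategy offers a route with no carbon–metal bond in the presence of C–Br bonds, and one step after the key step instead of three.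

Alternative 3: The three C–Br bonds (C3–Br, C5–Br, C4'–Br) are disconnected. The symmetrical bis-phenol A9 is monotosylated to A8, which is brominated three times with KBr and H2O2 under NH4VO3 catalysis (pentavalent vanadium) to give A7. Methylation and detosylation would finish the synthesis.
- For it: it is the shortest plan, four steps from A9, and every step is classical. The free ring A hydroxyl activates C3 and C5, and the ether oxygen directs ring B bromination para, to C4'.
- Against it: monotosylation of A9 is statistical. The third bromination falls on the tosylate-deactivated ring B and is much slower than the first two, so it competes with a further bromination of ring A at C4 or C6 and with attack at C2' of ring B. Under- and over-brominated diaryl ethers and regioisomers are hard to separate and to tell apart.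
- Comparison: alternative 3 is clearly stronger on step count and cost. The chosen strategy offers a defined origin for each bromine, by construction and not by directing effects, which for this class of compounds is worth the extra steps.

Key step: step 6

Remark: 4-hydroxy-2H-pyran-2-one (9) is assumed to be purchasable; the target has no stereocenter, and the transient stereocenters of 11 and 12 are formed without control and erased on aromatisation.

## Route

Step 1
Reactants: 1 3,5-dibromo-2-hydroxybenzaldehyde
Product: 2 3,5-dibromo-2-methoxybenzaldehyde
Conditions: MeI, K2CO3, DMF, rt
Reagents that add atoms: iodomethane, CI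
Why: Williamson O-methylation; the phenol, acidified by the ortho formyl group and two bromines, is deprotonated by K2CO3 and methylated by SN2, which fixes the ring A C2 oxygen as the methyl ether before the second oxygen exists.

Step 2
Reactants: 2 3,5-dibromo-2-methoxybenzaldehyde
Product: 4 3,5-dibromo-2-methoxyphenol, via 3,5-dibromo-2-methoxyphenyl formate 3 (not isolated)
Conditions: mCPBA, CH2Cl2, 40 °C; then KOH, MeOH/H2O, rt; HCl work-up
Reagents that add atoms: 3-chloroperoxybenzoic acid (mCPBA), OOC(=O)c1cccc(Cl)c1
Why: Baeyer–Villiger (Dakin-type) oxidation; in the Criegee intermediate the aryl group, supported by the ortho methoxy donor, should migrate to oxygen to give formate 3, which is saponified in the same flask. The C–Br bonds and the methyl ether are inert to peracid and to cold hydroxide.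

Step 3
Reactants: 4 3,5-dibromo-2-methoxyphenol; 5 bromoacetic acid
Product: 6 (3,5-dibromo-2-methoxyphenoxy)acetic acid
Conditions: NaOH, H2O, 100 °C; then HCl
Reagents that add atoms: none
Why: Williamson ether synthesis, the classical preparation of aryloxyacetic acids; the phenoxide of 4 displaces bromide from the bromoacetate anion at a primary carbon, and acidification should precipitate 6.

Step 4
Reactants: 6 (3,5-dibromo-2-methoxyphenoxy)acetic acid
Product: 8 1,5-dibromo-3-{[2,2-bis(trimethylsilyloxy)ethenyl]oxy}-2-methoxybenzene, via trimethylsilyl (3,5-dibromo-2-methoxyphenoxy)acetate 7 (not isolated)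
Conditions: Me3SiOTf (2.3 equiv), Et3N (2.6 equiv), Et2O, 0 °C to rt
Reagents that add atoms: trimethylsilyl trifluoromethanesulfonate, C[Si](C)(C)OS(=O)(=O)C(F)(F)F
Why: O-silylation of the acid gives 7; a second equivalent of silyl triflate then activates the ester carbonyl while Et3N removes the alpha hydrogen acidified by the aryloxy group (soft enolisation to a bis-silyl ketene acetal). No strong base meets the C–Br bonds, and 8 is separated from the ammonium triflate under argon and used crude.

Step 5
Reactants: 9 4-hydroxy-2H-pyran-2-one
Product: 10 4-bromo-2H-pyran-2-one
Conditions: Bu4NBr, P2O5, toluene, 100 °C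
Reagents that add atoms: tetrabutylammonium bromide, CCCC[N+](CCCC)(CCCC)CCCC.[Br-]
Why: Deoxybromination of a vinylogous carboxylic acid; P2O5 turns the C4 hydroxyl into a phosphate leaving group and bromide replaces it by addition–elimination at C4. This reagent pair is established for 4-hydroxy-2-pyrones and 4-hydroxycoumarins and contains no formylating species.

Step 6
Reactants: 8 1,5-dibromo-3-{[2,2-bis(trimethylsilyloxy)ethenyl]oxy}-2-methoxybenzene; 10 4-bromo-2H-pyran-2-one
Product: 13 [5-bromo-2-(3,5-dibromo-2-methoxyphenoxy)phenoxy]trimethylsilane, via bridged lactone cycloadduct 11 (not isolated), via bis(silyloxy)cyclohexadiene 12 (not isolated)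
Conditions: 8 (3 equiv), toluene, sealed tube, 130 °C
Reagents that add atoms: none
Why: The ketene acetal 8 is a strongly electron-rich alkene with its largest HOMO coefficient on the aryloxy-bearing CH carbon, and the pyrone 10 is an electron-poor cyclic diene with its LUMO largest at C6, so a thermal inverse-electron-demand Diels–Alder reaction should join the aryloxy carbon to pyrone C6 (C1'–C2') and the acetal carbon to pyrone C3 (C5'–C6') to give the bridged lactone 11. Retro-[4+2] extrusion of CO2 from 11 leaves the cyclohexadiene 12, in which ionisation of the doubly allylic silyl ketal carbon and loss of the single hydrogen at C1' (net 1,2-elimination of Me3SiOH) should deliver the arene 13. The closest known reaction type is the benzannulation of 2-pyrones with ketene acetals, which gives oxygenated benzenes after loss of CO2 and an alcohol or silanol. Ring B is closed by an intermolecular [4+2] cycloaddition that builds a six-membered carbocycle from four pyrone carbons and the two ketene acetal carbons. No stereocenter remains in 13, and those of 11 and 12 are erased on aromatisation, so endo/exo and facial selectivity do not matter. The step needs regioselectivity (aryloxy carbon to pyrone C6, which puts bromine para to C1' and meta to C6'); this is secured by the matched polarisation of the two partners, reinforced by the C4 bromine donating toward C3. It also needs cycloaddition to outrun conjugate addition–elimination at the bromine-bearing C4, which the absence of any Lewis acid, the non-polar solvent and the concerted thermal pathway favour. An excess of 8 is used because the silanol set free can protonate the ketene acetal.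

Step 7
Reactants: 13 [5-bromo-2-(3,5-dibromo-2-methoxyphenoxy)phenoxy]trimethylsilane
Product: 14 5-bromo-2-(3,5-dibromo-2-methoxyphenoxy)phenol
Conditions: 1 M HCl, THF, rt (on crude 13)
Reagents that add atoms: none
Why: Acid-catalysed hydrolysis of an aryl trimethylsilyl ether (desilylation); the Si–O bond should cleave at room temperature while the methyl ether, the diaryl ether and the three C–Br bonds are stable.

## Compound list

1 | 3,5-dibromo-2-hydroxybenzaldehyde | O=Cc1cc(Br)cc(Br)c1O | starting material
2 | 3,5-dibromo-2-methoxybenzaldehyde | COc1c(Br)cc(Br)cc1C=O | intermediate
3 | 3,5-dibromo-2-methoxyphenyl formate | COc1c(Br)cc(Br)cc1OC=O | intermediate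
4 | 3,5-dibromo-2-methoxyphenol | COc1c(Br)cc(Br)cc1O | intermediate
5 | bromoacetic acid | OC(=O)CBr | starting material
6 | (3,5-dibromo-2-methoxyphenoxy)acetic acid | COc1c(Br)cc(Br)cc1OCC(=O)O | intermediate
7 | trimethylsilyl (3,5-dibromo-2-methoxyphenoxy)acetate | COc1c(Br)cc(Br)cc1OCC(=O)O[Si](C)(C)C | intermediate
8 | 1,5-dibromo-3-{[2,2-bis(trimethylsilyloxy)ethenyl]oxy}-2-methoxybenzene | COc1c(Br)cc(Br)cc1OC=C(O[Si](C)(C)C)O[Si](C)(C)C | intermediate
9 | 4-hydroxy-2H-pyran-2-one | O=C1C=C(O)C=CO1 | starting material
10 | 4-bromo-2H-pyran-2-one | O=C1C=C(Br)C=CO1 | intermediate
11 | 5-bromo-7-(3,5-dibromo-2-methoxyphenoxy)-8,8-bis(trimethylsilyloxy)-2-oxabicyclo[2.2.2]oct-5-en-3-one (racemic, endo and exo adducts, configuration not controlled) | COc1c(Br)cc(Br)cc1OC1C2C=C(Br)C(C(=O)O2)C1(O[Si](C)(C)C)O[Si](C)(C)C | intermediate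
12 | 1,5-dibromo-3-{[4-bromo-6,6-bis(trimethylsilyloxy)cyclohexa-2,4-dien-1-yl]oxy}-2-methoxybenzene (racemic) | COc1c(Br)cc(Br)cc1OC1C=CC(Br)=CC1(O[Si](C)(C)C)O[Si](C)(C)C | intermediate
13 | [5-bromo-2-(3,5-dibromo-2-methoxyphenoxy)phenoxy]trimethylsilane | COc1c(Br)cc(Br)cc1Oc1ccc(Br)cc1O[Si](C)(C)C | intermediate
14 | 5-bromo-2-(3,5-dibromo-2-methoxyphenoxy)phenol | COc1c(Br)cc(Br)cc1Oc1ccc(Br)cc1O | target

## Step count and least certain steps

Total step count: 7. Longest linear sequence: 6 (steps 1, 2, 3, 4, 6, 7); step 5 is a one-step branch.

Step 6 (key step). The most likely failure is that the cycloaddition is too slow at a temperature the ketene acetal tolerates. The pyrone has no ester activating group and the dienophile is trisubstituted, so oxygen-to-carbon silyl migration in 8, its protonolysis by released silanol, or stepwise conjugate addition with displacement of bromide at C4 may take over. The fallback gives up ring construction and makes the diaryl ether by nucleophilic aromatic substitution. It sets out from 4 and comes back at 14. Phenol 4 and 5-bromo-2-fluorobenzaldehyde (K2CO3, N,N-dimethylacetamide, 120 °C) should give 5-bromo-2-(3,5-dibromo-2-methoxyphenoxy)benzaldehyde F1, the formyl group activating the ortho fluorine. Baeyer–Villiger oxidation with mCPBA in CH2Cl2, where the ortho aryloxy donor supports aryl migration, should give 5-bromo-2-(3,5-dibromo-2-methoxyphenoxy)phenyl formate F2. Hydrolysis with KOH in aqueous MeOH then gives 14.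

Step 4. Enolisation may be incomplete, silylation may occur on carbon instead of oxygen, or the very moisture-sensitive bis-trimethylsilyl acetal may hydrolyse back to the ester while the ammonium salt is removed. The fallback switches to stepwise kinetic enolisation with a robust silyl group. It sets out from 6 and comes back at 14. Acid 6 with t-BuMe2SiCl and imidazole in DMF gives tert-butyldimethylsilyl (3,5-dibromo-2-methoxyphenoxy)acetate F3. Deprotonation with LiN(SiMe3)2 in THF/DMPU at −78 °C and trapping with t-BuMe2SiCl should give the isolable 1,5-dibromo-3-{[2,2-bis(tert-butyldimethylsilyloxy)ethenyl]oxy}-2-methoxybenzene F4. LiN(SiMe3)2 is chosen over LiN(iPr)2 so that the ring A hydrogen between the two bromines is not metalated. Heating F4 with 10 as in step 6 gives [5-bromo-2-(3,5-dibromo-2-methoxyphenoxy)phenoxy](tert-butyl)dimethylsilane F5, and Bu4NF in THF releases 14.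

Step 5. The 6-unsubstituted pyrone is more exposed to nucleophilic ring opening than its 6-methyl analogue, so hot acidic phosphorus reagents may cause decomposition or poor conversion, and the small product may be lost on isolation. The fallback separates activation from displacement. It sets out from 9 and comes back at 10. Compound 9 with (CF3SO2)2O and Et3N in CH2Cl2 at −78 °C gives 2-oxo-2H-pyran-4-yl trifluoromethanesulfonate F6. LiBr in acetone at rt to 50 °C should exchange the triflate for bromide by addition–elimination at C4, giving 10.

Step 2. Hydride migration may compete with aryl migration in the Criegee intermediate, leading to over-oxidation of the formyl group instead of oxygen insertion. The two bromines lower the migratory aptitude of the ring, and the flanked methoxy group is twisted out of conjugation. The fallback replaces the aldehyde by a methyl ketone, where aryl competes only with methyl. It sets out from 2 and comes back at 4. Aldehyde 2 with MeMgBr in THF at 0 °C gives racemic 1-(3,5-dibromo-2-methoxyphenyl)ethan-1-ol F7. Oxidation with MnO2 in CH2Cl2 gives 1-(3,5-dibromo-2-methoxyphenyl)ethan-1-one F8. Baeyer–Villiger oxidation with mCPBA and catalytic CF3CO2H gives 3,5-dibromo-2-methoxyphenyl acetate F9, and methanolysis with K2CO3 in MeOH returns 4.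

## Further compounds

F1 | step 6 | 5-bromo-2-(3,5-dibromo-2-methoxyphenoxy)benzaldehyde | COc1c(Br)cc(Br)cc1Oc1ccc(Br)cc1C=O
F2 | step 6 | 5-bromo-2-(3,5-dibromo-2-methoxyphenoxy)phenyl formate | COc1c(Br)cc(Br)cc1Oc1ccc(Br)cc1OC=O
F3 | step 4 | tert-butyldimethylsilyl (3,5-dibromo-2-methoxyphenoxy)acetate | COc1c(Br)cc(Br)cc1OCC(=O)O[Si](C)(C)C(C)(C)C
F4 | step 4 | 1,5-dibromo-3-{[2,2-bis(tert-butyldimethylsilyloxy)ethenyl]oxy}-2-methoxybenzene | COc1c(Br)cc(Br)cc1OC=C(O[Si](C)(C)C(C)(C)C)O[Si](C)(C)C(C)(C)C
F5 | step 4 | [5-bromo-2-(3,5-dibromo-2-methoxyphenoxy)phenoxy](tert-butyl)dimethylsilane | COc1c(Br)cc(Br)cc1Oc1ccc(Br)cc1O[Si](C)(C)C(C)(C)C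
F6 | step 5 | 2-oxo-2H-pyran-4-yl trifluoromethanesulfonate | O=C1C=C(OS(=O)(=O)C(F)(F)F)C=CO1
F7 | step 2 | 1-(3,5-dibromo-2-methoxyphenyl)ethan-1-ol (racemic) | COc1c(Br)cc(Br)cc1C(C)O
F8 | step 2 | 1-(3,5-dibromo-2-methoxyphenyl)ethan-1-one | COc1c(Br)cc(Br)cc1C(C)=O
F9 | step 2 | 3,5-dibromo-2-methoxyphenyl acetate | COc1c(Br)cc(Br)cc1OC(C)=O
A1 | alternative 1 | 5-bromo-2-(5-bromo-2-hydroxyphenoxy)phenyl 4-methylbenzenesulfonate | Oc1ccc(Br)cc1Oc1ccc(Br)cc1OS(=O)(=O)c1ccc(C)cc1
A2 | alternative 1 | 5-bromo-2-(2-oxopropoxy)phenyl 4-methylbenzenesulfonate | CC(=O)COc1ccc(Br)cc1OS(=O)(=O)c1ccc(C)cc1
A3 | alternative 1 | 2-bromopropanedial (bromomalonaldehyde) | O=CC(Br)C=O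
A4 | alternative 2 | 2-{2,4-dibromo-6-[4-bromo-2-(methoxymethoxy)phenoxy]phenyl}-4,4,5,5-tetramethyl-1,3,2-dioxaborolane | COCOc1cc(Br)ccc1Oc1cc(Br)cc(Br)c1B1OC(C)(C)C(C)(C)O1
A5 | alternative 2 | 2,4-dibromo-6-iodophenyl trifluoromethanesulfonate | FC(F)(F)S(=O)(=O)Oc1c(I)cc(Br)cc1Br
A6 | alternative 2 | 4-bromo-2-(methoxymethoxy)phenol | COCOc1cc(Br)ccc1O
A7 | alternative 3 | 5-bromo-2-(3,5-dibromo-2-hydroxyphenoxy)phenyl 4-methylbenzenesulfonate | Cc1ccc(cc1)S(=O)(=O)Oc1cc(Br)ccc1Oc1cc(Br)cc(Br)c1O
A8 | alternative 3 | 2-(2-hydroxyphenoxy)phenyl 4-methylbenzenesulfonate | Cc1ccc(cc1)S(=O)(=O)Oc1ccccc1Oc1ccccc1O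
A9 | alternative 3 | 2,2'-oxydiphenol | Oc1ccccc1Oc1ccccc1O
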